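Without the C3 benzyl group, the γ-lactone ring (O1, C2, C3, C4, C5) is a 3-substituted cyclobutanone with one oxygen inserted, and its stereocentre C4 is the prochiral ring carbon of that ketone. A catalyst-controlled Baeyer–Villiger ring expansion therefore makes the C2–O1 and O1–C5 bonds, the five-membered ring and C4 in one operation. Its precursor is the cyclobutanone carrying the finished (S)-C7' silyloxy(3,4-dimethoxyphenyl)methyl arm; it is unveiled from an exocyclic methylene group, so that no acid meets the benzylic silyl ether. trans-Selective benzylation at C3 and two mild deprotections complete the route.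

Key step: step 5

Remark: the lactone is numbered O1, C2 (carbonyl), C3, C4, C5, and C7' is the carbinol carbon on C4; the target is read as (3R,4R,7'S) with the C3 and C4 substituents trans, and the sense of induction of each chiral catalyst on these substrates is taken by analogy and would be confirmed on small scale.

Step 1
Reactants: 1 3-methylidenecyclobutane-1-carbonitrile; 2 4-bromoveratrole (4-bromo-1,2-dimethoxybenzene)
Product: 5 (3,4-dimethoxyphenyl)(3-methylidenecyclobutyl)methanone, via Grignard reagent 3 (not isolated), via N-magnesio ketimine 4 (not isolated)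
Conditions: 2, Mg, I2 (cat.), THF, rt to 50 °C; then 1, CuBr (2 mol%), THF, 60 °C; then 1 M aq. HCl, 0 °C to rt
Reagents that add atoms: water, O
Why: Grignard addition to a nitrile stops at the N-magnesio ketimine, which cannot take up a second aryl group, and cold dilute acid should hydrolyse it to the aryl ketone without touching the 1,1-disubstituted alkene; CuBr is the usual accelerator for α-branched nitriles.

Step 2
Reactants: 5 (3,4-dimethoxyphenyl)(3-methylidenecyclobutyl)methanone
Product: 6 (S)-(3,4-dimethoxyphenyl)(3-methylidenecyclobutyl)methanol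
Conditions: H2 (8 atm), RuCl2[(R)-xylbinap][(R)-daipen] (0.2 mol%), t-BuOK (2 mol%), i-PrOH, rt
Reagents that add atoms: none
Why: Noyori asymmetric hydrogenation, in which the ruthenium hydride and the amine N–H deliver hydride and proton to the carbonyl in an outer-sphere transition state that leaves unactivated alkenes alone; this catalyst family differentiates aryl from α-branched alkyl groups well, and the (R,R) complex is expected by analogy with simple aryl alkyl ketones to set C7' as S (the antipodal complex is taken if the check shows the opposite sense).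

Step 3
Reactants: 6 (S)-(3,4-dimethoxyphenyl)(3-methylidenecyclobutyl)methanol
Product: 7 tert-butyl[(S)-(3,4-dimethoxyphenyl)(3-methylidenecyclobutyl)methoxy]dimethylsilane
Conditions: TBSCl, imidazole, DMF, rt
Reagents that add atoms: tert-butyldimethylsilyl chloride, CC(C)(C)[Si](C)(C)Cl
Why: Imidazole-mediated silyl ether formation takes place at oxygen, so C7' is untouched, and the bulky silyl ether later shields one face of the lactone.

Step 4
Reactants: 7 tert-butyl[(S)-(3,4-dimethoxyphenyl)(3-methylidenecyclobutyl)methoxy]dimethylsilane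
Product: 9 3-[(S)-(tert-butyldimethylsilyloxy)(3,4-dimethoxyphenyl)methyl]cyclobutan-1-one, via vicinal diol 8 (not isolated)
Conditions: K2OsO4·2H2O (2 mol%), NaIO4 (4 equiv), 2,6-lutidine (2 equiv), 1,4-dioxane/H2O 3:1, rt
Reagents that add atoms: sodium periodate, [Na+].[O-]I(=O)(=O)=O
Why: Lemieux–Johnson oxidation, in which catalytic osmium tetroxide dihydroxylates the exocyclic alkene and periodate cleaves the diol to the cyclobutanone and formaldehyde; the lutidine-buffered, near-neutral medium should spare the benzylic silyl ether and the dimethoxyarene.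

Step 5
Reactants: 9 3-[(S)-(tert-butyldimethylsilyloxy)(3,4-dimethoxyphenyl)methyl]cyclobutan-1-one; 10 hydrogen peroxide
Product: 12 (R)-4-[(S)-(tert-butyldimethylsilyloxy)(3,4-dimethoxyphenyl)methyl]dihydrofuran-2(3H)-one, via Criegee adduct 11 (not isolated)
Conditions: 30% aq. H2O2 (1.5 equiv), 3,3'-di(pyren-1-yl)-5,5',6,6',7,7',8,8'-octahydro-1,1'-binaphthyl-2,2'-diyl hydrogen phosphate (10 mol%, antipode matched with C7'), CHCl3, −40 °C
Reagents that add atoms: hydrogen peroxide, OO
Why: The phosphoric acid hydrogen-bonds both the carbonyl and H2O2, the peroxide adds to the strained ketone to give Criegee adduct 11, and the α-CH2 anti-periplanar to the O–O bond shifts to oxygen with loss of water, driven by release of four-ring strain. The closest known reaction is the chiral phosphoric acid-catalysed Baeyer–Villiger desymmetrisation of 3-substituted cyclobutanones with aqueous H2O2, an outcome also known with Baeyer–Villiger monooxygenases. The five-membered lactone is closed by ring expansion, a 1,2-shift of carbon to oxygen within the four-membered ring, so no exo or endo cyclisation mode applies. The new stereocentre C4 is fixed by which of the two diastereotopic CH2 groups migrates, a choice made by the chiral phosphate pocket that holds the Criegee adduct; both catalyst antipodes would be run on small scale and the one matched with C7' kept. The step needs selectivity only between these two CH2 groups, since both α-carbons are primary and regiochemistry is moot; the strained ketone should react far faster than the insulated dimethoxyarene, the weak acid at −40 °C should leave the benzylic silyl ether intact, and because C7' is already set any minor C4 epimer is a diastereomer that chromatography should remove.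

Step 6
Reactants: 13 4-(benzyloxy)-3-methoxybenzyl alcohol
Product: 14 4-(benzyloxy)-3-methoxybenzyl bromide
Conditions: PBr3 (0.4 equiv), Et2O, 0 °C
Reagents that add atoms: phosphorus tribromide, BrP(Br)Br
Why: Bromination of a benzylic alcohol through its phosphite ester and SN2 displacement by bromide; the aryl benzyl ether should be inert under these brief, cold conditions.

Step 7
Reactants: 12 (R)-4-[(S)-(tert-butyldimethylsilyloxy)(3,4-dimethoxyphenyl)methyl]dihydrofuran-2(3H)-one; 14 4-(benzyloxy)-3-methoxybenzyl bromide
Product: 16 (3R,4R)-3-[4-(benzyloxy)-3-methoxybenzyl]-4-[(S)-(tert-butyldimethylsilyloxy)(3,4-dimethoxyphenyl)methyl]dihydrofuran-2(3H)-one, via lithium enolate 15 (not isolated)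
Conditions: LiHMDS (1.1 equiv), THF, −78 °C; then 14, DMPU, −78 to −40 °C
Reagents that add atoms: none
Why: Enolate alkylation of a β-substituted γ-butyrolactone, in which the benzylic bromide attacks the planar lithium enolate on the face anti to the bulky C4 silyloxybenzyl group and so sets C3 as R, trans to C4; the silyloxy group sits γ to the enolate carbon, so no elimination pathway opens, and C4 and C7' are not deprotonated.

Step 8
Reactants: 16 (3R,4R)-3-[4-(benzyloxy)-3-methoxybenzyl]-4-[(S)-(tert-butyldimethylsilyloxy)(3,4-dimethoxyphenyl)methyl]dihydrofuran-2(3H)-one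
Product: 17 (3R,4R)-4-[(S)-(tert-butyldimethylsilyloxy)(3,4-dimethoxyphenyl)methyl]-3-(4-hydroxy-3-methoxybenzyl)dihydrofuran-2(3H)-one
Conditions: H2 (1 atm), 10% Pd/C, EtOAc, rt
Reagents that add atoms: none
Why: Hydrogenolysis of the aryl benzyl ether should be much faster than cleavage of the hindered, silylated benzylic C7'–O bond, and running it before desilylation in a neutral aprotic solvent keeps the C7' oxygen in place.

Step 9
Reactants: 17 (3R,4R)-4-[(S)-(tert-butyldimethylsilyloxy)(3,4-dimethoxyphenyl)methyl]-3-(4-hydroxy-3-methoxybenzyl)dihydrofuran-2(3H)-one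
Product: 18 (3R,4R)-4-[(S)-(3,4-dimethoxyphenyl)(hydroxy)methyl]-3-(4-hydroxy-3-methoxybenzyl)dihydrofuran-2(3H)-one (target)
Conditions: TBAF (1.5 equiv), AcOH (1.5 equiv), THF, 0 °C to rt
Reagents that add atoms: none
Why: Fluoride-mediated desilylation cleaves the O–Si bond; the acetic acid buffer keeps the freed C7' hydroxyl protonated, so it should neither attack the lactone carbonyl (acyl migration) nor epimerise C3, and no acid strong enough to ionise the electron-rich benzylic carbinol is present.

Compound list
1 | 3-methylidenecyclobutane-1-carbonitrile | C=C1CC(C1)C#N | starting material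
2 | 4-bromoveratrole (4-bromo-1,2-dimethoxybenzene) | COc1ccc(Br)cc1OC | starting material
3 | (3,4-dimethoxyphenyl)magnesium bromide | COc1ccc([Mg]Br)cc1OC | intermediate (not isolated)
4 | N-(bromomagnesio) ketimine of ketone 5 | C=C1CC(C1)C(=N[Mg]Br)c1ccc(OC)c(OC)c1 | intermediate (not isolated)
5 | (3,4-dimethoxyphenyl)(3-methylidenecyclobutyl)methanone | C=C1CC(C1)C(=O)c1ccc(OC)c(OC)c1 | intermediate
6 | (S)-(3,4-dimethoxyphenyl)(3-methylidenecyclobutyl)methanol | C=C1CC(C1)[C@H](O)c1ccc(OC)c(OC)c1 | intermediate
7 | tert-butyl[(S)-(3,4-dimethoxyphenyl)(3-methylidenecyclobutyl)methoxy]dimethylsilane | C=C1CC(C1)[C@H](O[Si](C)(C)C(C)(C)C)c1ccc(OC)c(OC)c1 | intermediate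
8 | 3-[(S)-(tert-butyldimethylsilyloxy)(3,4-dimethoxyphenyl)methyl]-1-(hydroxymethyl)cyclobutan-1-ol (cis/trans mixture at the ring) | OCC1(O)CC(C1)[C@H](O[Si](C)(C)C(C)(C)C)c1ccc(OC)c(OC)c1 | intermediate (not isolated)
9 | 3-[(S)-(tert-butyldimethylsilyloxy)(3,4-dimethoxyphenyl)methyl]cyclobutan-1-one | O=C1CC(C1)[C@H](O[Si](C)(C)C(C)(C)C)c1ccc(OC)c(OC)c1 | intermediate
10 | hydrogen peroxide | OO | starting material
11 | 3-[(S)-(tert-butyldimethylsilyloxy)(3,4-dimethoxyphenyl)methyl]-1-hydroperoxycyclobutan-1-ol (Criegee adduct, cis/trans mixture at the ring) | OOC1(O)CC(C1)[C@H](O[Si](C)(C)C(C)(C)C)c1ccc(OC)c(OC)c1 | intermediate (not isolated)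
12 | (R)-4-[(S)-(tert-butyldimethylsilyloxy)(3,4-dimethoxyphenyl)methyl]dihydrofuran-2(3H)-one | O=C1C[C@H](CO1)[C@H](O[Si](C)(C)C(C)(C)C)c1ccc(OC)c(OC)c1 | intermediate
13 | 4-(benzyloxy)-3-methoxybenzyl alcohol | COc1cc(CO)ccc1OCc1ccccc1 | starting material
14 | 4-(benzyloxy)-3-methoxybenzyl bromide | COc1cc(CBr)ccc1OCc1ccccc1 | intermediate
15 | lithium enolate of lactone 12 (lithium (R)-3-[(S)-(tert-butyldimethylsilyloxy)(3,4-dimethoxyphenyl)methyl]-2,3-dihydrofuran-5-olate) | [Li]OC1=C[C@H](CO1)[C@H](O[Si](C)(C)C(C)(C)C)c1ccc(OC)c(OC)c1 | intermediate (not isolated)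
16 | (3R,4R)-3-[4-(benzyloxy)-3-methoxybenzyl]-4-[(S)-(tert-butyldimethylsilyloxy)(3,4-dimethoxyphenyl)methyl]dihydrofuran-2(3H)-one | COc1cc(C[C@H]2C(=O)OC[C@@H]2[C@H](O[Si](C)(C)C(C)(C)C)c2ccc(OC)c(OC)c2)ccc1OCc1ccccc1 | intermediate
17 | (3R,4R)-4-[(S)-(tert-butyldimethylsilyloxy)(3,4-dimethoxyphenyl)methyl]-3-(4-hydroxy-3-methoxybenzyl)dihydrofuran-2(3H)-one | COc1cc(C[C@H]2C(=O)OC[C@@H]2[C@H](O[Si](C)(C)C(C)(C)C)c2ccc(OC)c(OC)c2)ccc1O | intermediate
18 | (3R,4R)-4-[(S)-(3,4-dimethoxyphenyl)(hydroxy)methyl]-3-(4-hydroxy-3-methoxybenzyl)dihydrofuran-2(3H)-one | COc1cc(C[C@H]2C(=O)OC[C@@H]2[C@H](O)c2ccc(OC)c(OC)c2)ccc1O | target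

Total step count: 9. Longest linear sequence: 8 steps (steps 1–5, then 7–9); step 6 is a one-step side branch.

Steps most likely to fail

1. Step 5. The catalyst may discriminate poorly between the two diastereotopic α-CH2 groups, because the 3-substituent is a branched alkyl group and the existing C7' centre may oppose the catalyst; turnover may also be slow next to the bulky silyl ether. The fallback sets out from 9 and replaces oxygen insertion by a group-selective deprotonation. A chiral lithium amide (lithium bis(1-phenylethyl)amide, matched antipode) with TESCl present in situ in THF at −100 °C should give the silyl enol ether tert-butyl{(S)-(3,4-dimethoxyphenyl)[(1R)-3-(triethylsilyloxy)cyclobut-2-en-1-yl]methoxy}dimethylsilane F1. Ozonolysis (O3, CH2Cl2/MeOH, −78 °C, stopped at the first excess of ozone) should cleave the enol ether to (3S,4S)-4-(tert-butyldimethylsilyloxy)-4-(3,4-dimethoxyphenyl)-3-formylbutanoic acid F2. This is reduced at once in the same flask with NaBH4 to (3R,4S)-4-(tert-butyldimethylsilyloxy)-4-(3,4-dimethoxyphenyl)-3-(hydroxymethyl)butanoic acid F3, before the α-formyl centre can epimerise. Mild acidification (aq. citric acid) should lactonise F3, and the route is rejoined at 12.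

2. Step 2. Enantiofacial discrimination between the aryl and the cyclobutyl group may be insufficient, or the exocyclic alkene may be partly saturated or isomerised under hydrogen. The fallback sets out from 1 and sets C7' in a C–C bond-forming step instead. DIBAL-H (toluene, −78 °C, Rochelle-salt work-up) should give 3-methylidenecyclobutane-1-carbaldehyde F4. Commercial (3,4-dimethoxyphenyl)boronic acid F5 is heated with Et2Zn in toluene (60 °C) to form (3,4-dimethoxyphenyl)(ethyl)zinc F6. F6 is then added to F4 at 0 °C in the presence of a chiral amino alcohol ligand (2-piperidino-1,1,2-triphenylethanol, 10 mol%, antipode chosen for the S carbinol), a known catalytic enantioselective aryl transfer to aldehydes. The route is rejoined at 6.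

3. Step 8. Over-reduction may occur, that is hydrogenolytic cleavage of the electron-rich benzylic C7'–O bond, or the silyl group may be lost on the catalyst surface. The fallback sets out from 12 and avoids hydrogenation altogether by carrying the phenol as a silyl ether. Commercial 4-(tert-butyldimethylsilyloxy)-3-methoxybenzaldehyde F7 is reduced (NaBH4, MeOH, 0 °C) to 4-(tert-butyldimethylsilyloxy)-3-methoxybenzyl alcohol F8. An Appel reaction (CBr4, PPh3, CH2Cl2, 0 °C) should convert F8 into 4-(tert-butyldimethylsilyloxy)-3-methoxybenzyl bromide F9, which is used at once. Alkylation of enolate 15 (from 12, LiHMDS, THF, −78 °C) with F9 should give (3R,4R)-4-[(S)-(tert-butyldimethylsilyloxy)(3,4-dimethoxyphenyl)methyl]-3-[4-(tert-butyldimethylsilyloxy)-3-methoxybenzyl]dihydrofuran-2(3H)-one F10. One buffered fluoride treatment (TBAF/AcOH, THF, 0 °C to rt) should remove both silyl groups, and the route is rejoined at 18.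

Further compounds
F1 | step 5 | tert-butyl{(S)-(3,4-dimethoxyphenyl)[(1R)-3-(triethylsilyloxy)cyclobut-2-en-1-yl]methoxy}dimethylsilane | CC[Si](CC)(CC)OC1=C[C@@H](C1)[C@H](O[Si](C)(C)C(C)(C)C)c1ccc(OC)c(OC)c1
F2 | step 5 | (3S,4S)-4-(tert-butyldimethylsilyloxy)-4-(3,4-dimethoxyphenyl)-3-formylbutanoic acid | O=C[C@@H](CC(=O)O)[C@H](O[Si](C)(C)C(C)(C)C)c1ccc(OC)c(OC)c1
F3 | step 5 | (3R,4S)-4-(tert-butyldimethylsilyloxy)-4-(3,4-dimethoxyphenyl)-3-(hydroxymethyl)butanoic acid | OC[C@@H](CC(=O)O)[C@H](O[Si](C)(C)C(C)(C)C)c1ccc(OC)c(OC)c1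
F4 | step 2 | 3-methylidenecyclobutane-1-carbaldehyde | C=C1CC(C1)C=O
F5 | step 2 | (3,4-dimethoxyphenyl)boronic acid | OB(O)c1ccc(OC)c(OC)c1
F6 | step 2 | (3,4-dimethoxyphenyl)(ethyl)zinc | CC[Zn]c1ccc(OC)c(OC)c1
F7 | step 8 | 4-(tert-butyldimethylsilyloxy)-3-methoxybenzaldehyde | COc1cc(C=O)ccc1O[Si](C)(C)C(C)(C)C
F8 | step 8 | 4-(tert-butyldimethylsilyloxy)-3-methoxybenzyl alcohol | COc1cc(CO)ccc1O[Si](C)(C)C(C)(C)C
F9 | step 8 | 4-(tert-butyldimethylsilyloxy)-3-methoxybenzyl bromide | COc1cc(CBr)ccc1O[Si](C)(C)C(C)(C)C
F10 | step 8 | (3R,4R)-4-[(S)-(tert-butyldimethylsilyloxy)(3,4-dimethoxyphenyl)methyl]-3-[4-(tert-butyldimethylsilyloxy)-3-methoxybenzyl]dihydrofuran-2(3H)-one | COc1cc(C[C@H]2C(=O)OC[C@@H]2[C@H](O[Si](C)(C)C(C)(C)C)c2ccc(OC)c(OC)c2)ccc1O[Si](C)(C)C(C)(C)C
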